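**Plan**

Numbering: C1 is the lactone carbonyl, C2 carries the ethyl group, C27 carries the lactone oxygen, C28 is its methyl.

1. Retrosynthetic cuts: C5–C6 (ring closure, with C5 raised to the acyl/ketone level), the C1–O ester, C21–C22 and C19–C20 (Stille), C10–C11 (Mukaiyama aldol), C12–C13 (Claisen), C14–C15 and C2–C3 (Evans aldols), C26–C27 (crotylboration).
2. Forward: fragment 1 (C22–C28 iododienol 8), fragment 2 (C1–C5 acid 17, esterified to 8 and oxidised to acid 21) and fragment 3 (C6–C19 diiodide 41, from C11–C19 aldehyde 35 and 5-chloropentan-2-one as C6–C10) are joined through the pentaene by two Stille couplings around a C20–C21 bis-stannane. The 28-membered ring (C1–C27 plus the lactone oxygen) is closed last at C5–C6.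
3. Enabling feature: C6, C7 and C8 are three plain methylenes between the C5 and C9 oxygens, so C6 can be a primary iodide/radical with no β-leaving group. C5, between C4H2 and C6 and β to the C3 oxygen, can be an acyl carbon (2-pyridyl thioester). Nickel-mediated acyl–alkyl coupling closes the ring as the C5 ketone, which the C3 hydroxyl then directs to the 1,3-anti alcohol.
4. Stereochemistry: C26/C27 by Brown (Z)-crotylboration; C2/C3 and C14/C15 by Evans syn-aldols with the same (S)-benzyl auxiliary. Relayed from these: C13 (anti, from C15), C11 (1,3-anti, from C13), C9 (syn, from C11) and C5 (anti, from C3). All E-alkenes come from cross-metathesis, Takai olefinations and (E)-1,2-bis(tributylstannyl)ethene.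

Key step: step 29

Remark: the free target is assumed to persist as the 28-membered lactone (no translactonisation onto the C5 hydroxyl) under the buffered fluoride conditions of the last step; iododienes, stannanes and polyenes are handled in the dark under argon.

**Fragment 1 (C22–C28)**

Step 1
Reactants: 1 acetaldehyde; 2 (Z)-but-2-ene
Product: 4 (2R,3R)-3-methylpent-4-en-2-ol, via (Z)-crotyldiisopinocampheylborane 3 (not isolated)
Conditions: 2, KOt-Bu, n-BuLi, THF, −78 to −45 °C; (−)-Ipc2BOMe, −78 °C; BF3·OEt2; 1, −78 °C; then NaOH, H2O2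
Reagents that add atoms: none
Why: Brown crotylboration through a chair (Zimmerman–Traxler) transition state, in which the Z-crotyl geometry gives the syn methyl/hydroxyl pair and the isopinocampheyl groups of the reagent made from (−)-Ipc2BOMe select the aldehyde face, should set C26 and C27 as R,R.

Step 2
Reactants: 4; 5 (E)-but-2-enal
Product: 6 (2E,4R,5R)-5-hydroxy-4-methylhex-2-enal
Conditions: 5 (5 equiv), second-generation Hoveyda–Grubbs catalyst (5 mol%), CH2Cl2, 40 °C
Reagents that add atoms: none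
Why: Olefin cross-metathesis of the terminal alkene with an excess of the electron-poor enal should give the E-enal with loss of propene and without touching C26/C27.

Step 3
Reactants: 6; 7 iodoform
Product: 8 (2R,3R,4E,6E)-7-iodo-3-methylhepta-4,6-dien-2-ol
Conditions: CrCl2, 7, THF, 0 °C, dark
Reagents that add atoms: none
Why: Takai olefination, in which the geminal dichromium species from CHI3 adds to the aldehyde and eliminates to the E-vinyl iodide, tolerates the free hydroxyl and should extend the enal to the E,E-iododiene.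

**Fragment 2 (C1–C5, joined to fragment 1)**

Step 4
Reactants: 9 3-[(4-methoxybenzyl)oxy]propan-1-ol
Product: 10 3-[(4-methoxybenzyl)oxy]propanal
Conditions: TEMPO (10 mol%), PhI(OAc)2, CH2Cl2, rt
Reagents that add atoms: none
Why: The oxoammonium (TEMPO/PhI(OAc)2) oxidation of a primary alcohol stops at the aldehyde in anhydrous CH2Cl2 and leaves the PMB ether intact.

Step 5
Reactants: 11 (S)-4-benzyl-1,3-oxazolidin-2-one; 12 butanoyl chloride
Product: 13 (S)-4-benzyl-3-butanoyl-1,3-oxazolidin-2-one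
Conditions: n-BuLi, THF, −78 °C; 12, −78 to 0 °C
Reagents that add atoms: none
Why: N-Acylation of the lithiated oxazolidinone by the acid chloride is the standard entry to Evans imides.

Step 6
Reactants: 13; 10
Product: 15 (S)-4-benzyl-3-{(2S,3R)-2-ethyl-3-hydroxy-5-[(4-methoxybenzyl)oxy]pentanoyl}-1,3-oxazolidin-2-one, via dibutylboron (Z)-enolate 14 (not isolated)
Conditions: Bu2BOTf, i-Pr2NEt, CH2Cl2, −78 to 0 °C; 10, −78 to 0 °C; pH 7 buffer, MeOH, H2O2
Reagents that add atoms: none
Why: Evans syn-aldol, in which the Z-boron enolate reacts through a chair transition state with the auxiliary carbonyl dipole opposed and the benzyl group shielding one enolate face, should set C2 (S) and C3 (R) with ethyl and hydroxyl syn.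

Step 7
Reactants: 15
Product: 16 (S)-4-benzyl-3-{(2S,3R)-2-ethyl-5-[(4-methoxybenzyl)oxy]-3-(triethylsilyloxy)pentanoyl}-1,3-oxazolidin-2-one
Conditions: Et3SiOTf, 2,6-lutidine, CH2Cl2, −78 °C
Reagents that add atoms: triethylsilyl trifluoromethanesulfonate, CC[Si](CC)(CC)OS(=O)(=O)C(F)(F)F
Why: Silyl triflate/lutidine silylation protects the hindered C3 hydroxyl as the one silyl ether that can later be removed selectively.

Step 8
Reactants: 16
Product: 17 (2S,3R)-2-ethyl-5-[(4-methoxybenzyl)oxy]-3-(triethylsilyloxy)pentanoic acid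
Conditions: LiOH, H2O2, THF/H2O, 0 °C; Na2SO3; cold dilute HCl to pH 4
Reagents that add atoms: hydrogen peroxide, OO
Why: Lithium hydroperoxide attacks the exocyclic imide carbonyl selectively, so the auxiliary is released without epimerising C2 or eliminating the C3 silyloxy group.

Step 9
Reactants: 17; 8
Product: 19 (2R,3R,4E,6E)-7-iodo-3-methylhepta-4,6-dien-2-yl (2S,3R)-2-ethyl-5-[(4-methoxybenzyl)oxy]-3-(triethylsilyloxy)pentanoate, via 2,4,6-trichlorobenzoic mixed anhydride 18 (not isolated)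
Conditions: 2,4,6-trichlorobenzoyl chloride, Et3N, toluene, rt; then 8, DMAP, rt
Reagents that add atoms: none
Why: Yamaguchi esterification (mixed anhydride, then DMAP acyl transfer) should acylate the hindered C27 hydroxyl with retention, because the C27–O bond is not broken.

Step 10
Reactants: 19
Product: 20 (2R,3R,4E,6E)-7-iodo-3-methylhepta-4,6-dien-2-yl (2S,3R)-2-ethyl-5-hydroxy-3-(triethylsilyloxy)pentanoate
Conditions: DDQ, CH2Cl2/pH 7 buffer, 0 °C
Reagents that add atoms: none
Why: Oxidative cleavage of the PMB ether by DDQ in buffered wet CH2Cl2 leaves the TES ether, the ester and the electron-poor iododiene untouched.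

Step 11
Reactants: 20
Product: 21 (3R,4S)-4-({[(2R,3R,4E,6E)-7-iodo-3-methylhepta-4,6-dien-2-yl]oxy}carbonyl)-3-(triethylsilyloxy)hexanoic acid
Conditions: TEMPO (20 mol%), PhI(OAc)2, MeCN/H2O, 0 °C to rt
Reagents that add atoms: water, O
Why: In aqueous acetonitrile the TEMPO/PhI(OAc)2 oxidation carries the primary alcohol through the aldehyde hydrate to the carboxylic acid, bringing C5 to the acyl level in one operation.

**Fragment 3 (C6–C19)**

Step 12
Reactants: 22 fumaraldehyde bis(dimethyl acetal)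
Product: 23 (E)-4,4-dimethoxybut-2-enal
Conditions: Amberlyst-15, acetone, H2O (1 equiv), rt
Reagents that add atoms: water, O
Why: Acid-catalysed hydrolysis stops after one acetal because the conjugated aldehyde formed deactivates the remaining acetal towards ionisation.

Step 13
Reactants: 23; 7
Product: 24 (1E,3E)-1-iodo-5,5-dimethoxypenta-1,3-diene
Conditions: CrCl2, 7, THF, 0 °C, dark
Reagents that add atoms: none
Why: Takai olefination of the enal should give the E,E-iododiene, and the acetal is inert to the chromium reagent.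

Step 14
Reactants: 24
Product: 25 (2E,4E)-5-iodopenta-2,4-dienal
Conditions: aq. oxalic acid, THF, rt, dark
Reagents that add atoms: water, O
Why: Mild acid hydrolysis of the allylic dimethyl acetal releases the dienal without isomerising the iododiene.

Step 15
Reactants: 26 (S)-4-benzyl-3-propanoyl-1,3-oxazolidin-2-one; 25
Product: 28 (S)-4-benzyl-3-[(2S,3R,4E,6E)-3-hydroxy-7-iodo-2-methylhepta-4,6-dienoyl]-1,3-oxazolidin-2-one, via dibutylboron (Z)-enolate 27 (not isolated)
Conditions: Bu2BOTf, i-Pr2NEt, CH2Cl2, −78 to 0 °C; 25, −78 to 0 °C; pH 7 buffer, MeOH, H2O2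
Reagents that add atoms: none
Why: The same Evans syn-aldol manifold as in step 6 should set C14 and C15 with methyl and hydroxyl syn, under control of the (S)-benzyl auxiliary.

Step 16
Reactants: 28
Product: 29 (2S,3R,4E,6E)-3-hydroxy-7-iodo-N-methoxy-N,2-dimethylhepta-4,6-dienamide
Conditions: MeONHMe·HCl, AlMe3, CH2Cl2, −20 to 0 °C; aq. potassium sodium tartrate
Reagents that add atoms: N,O-dimethylhydroxylamine hydrochloride, CNOC.Cl
Why: Aluminium-amide transamidation, directed to the exocyclic carbonyl by the free β-hydroxyl, gives the Weinreb amide and frees the auxiliary.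

Step 17
Reactants: 29; 30 methyl acetate
Product: 32 methyl (4S,5R,6E,8E)-5-hydroxy-9-iodo-4-methyl-3-oxonona-6,8-dienoate, via lithium enolate 31 (not isolated)
Conditions: 30 (4 equiv), LiN(i-Pr)2 (3.5 equiv), THF, −78 °C; 29, −78 to −40 °C; aq. NH4Cl
Reagents that add atoms: none
Why: Claisen-type acylation of the ester enolate by the Weinreb amide stops at the ketone because the chelated tetrahedral adduct collapses only on work-up, which adds C11 and C12.

Step 18
Reactants: 32
Product: 33 methyl (3R,4R,5R,6E,8E)-3,5-dihydroxy-9-iodo-4-methylnona-6,8-dienoate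
Conditions: Me4NBH(OAc)3, MeCN/AcOH, −30 °C
Reagents that add atoms: none
Why: Evans–Saksena reduction, in which the C15 hydroxyl exchanges onto boron and delivers hydride intramolecularly through a chair six-membered transition state, should set C13 1,3-anti to C15.

Step 19
Reactants: 33
Product: 34 methyl (3R,4R,5R,6E,8E)-3,5-bis[(tert-butyldimethylsilyl)oxy]-9-iodo-4-methylnona-6,8-dienoate
Conditions: t-BuMe2SiOTf, 2,6-lutidine, CH2Cl2, −78 to 0 °C (crude 33 used at once)
Reagents that add atoms: tert-butyldimethylsilyl trifluoromethanesulfonate, CC(C)(C)[Si](C)(C)OS(=O)(=O)C(F)(F)F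
Why: Immediate bis-silylation of the diol forestalls lactonisation of the 3,5-dihydroxy ester and installs the groups that stay to the end.

Step 20
Reactants: 34
Product: 35 (3R,4R,5R,6E,8E)-3,5-bis[(tert-butyldimethylsilyl)oxy]-9-iodo-4-methylnona-6,8-dienal
Conditions: i-Bu2AlH, CH2Cl2, −78 °C; MeOH; aq. potassium sodium tartrate
Reagents that add atoms: none
Why: Half-reduction of the methyl ester stops at the aldehyde because the aluminium hemiacetal is stable at −78 °C.

Step 21
Reactants: 36 5-chloropentan-2-one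
Product: 37 [(5-chloropent-1-en-2-yl)oxy]trimethylsilane
Conditions: LiN(i-Pr)2, Me3SiCl, THF, −78 °C (36 added to the base/silyl chloride mixture); pentane, filtration
Reagents that add atoms: chlorotrimethylsilane, C[Si](C)(C)Cl
Why: Kinetic deprotonation at the methyl group with in-situ silyl trapping gives the less substituted enol silane before the enolate can displace the chloride.

Step 22
Reactants: 35; 37
Product: 38 (6R,8R,9R,10R,11E,13E)-8,10-bis[(tert-butyldimethylsilyl)oxy]-1-chloro-6-hydroxy-14-iodo-9-methyltetradeca-11,13-dien-4-one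
Conditions: BF3·OEt2, CH2Cl2, −78 °C; aq. NaHCO3
Reagents that add atoms: none
Why: Mukaiyama aldol through an open transition state, in which the β-silyloxy stereocentre C13 of the BF3-bound aldehyde directs attack to the 1,3-anti face (dipole-minimised model), should join C10–C11 and set C11.

Step 23
Reactants: 38
Product: 39 (4S,6S,8R,9R,10R,11E,13E)-8,10-bis[(tert-butyldimethylsilyl)oxy]-1-chloro-14-iodo-9-methyltetradeca-11,13-diene-4,6-diol
Conditions: Et2BOMe, THF/MeOH, −78 °C; NaBH4; then MeOH co-evaporation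
Reagents that add atoms: none
Why: Narasaka–Prasad reduction, in which the boron chelate of the β-hydroxy ketone takes axial hydride from outside, should set C9 1,3-syn to C11.

Step 24
Reactants: 39
Product: 40 (1E,3E,5R,6R,7R,9S,11S)-5,7,9,11-tetrakis[(tert-butyldimethylsilyl)oxy]-14-chloro-1-iodo-6-methyltetradeca-1,3-diene
Conditions: t-BuMe2SiOTf, 2,6-lutidine, CH2Cl2, −78 to 0 °C
Reagents that add atoms: tert-butyldimethylsilyl trifluoromethanesulfonate, CC(C)(C)[Si](C)(C)OS(=O)(=O)C(F)(F)F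
Why: Bis-silylation completes a uniform silyl protection of the C9–C15 polyol.

Step 25
Reactants: 40
Product: 41 (1E,3E,5R,6R,7R,9S,11S)-5,7,9,11-tetrakis[(tert-butyldimethylsilyl)oxy]-1,14-diiodo-6-methyltetradeca-1,3-diene
Conditions: NaI, acetone, 56 °C, dark
Reagents that add atoms: sodium iodide, [Na+].[I-]
Why: Finkelstein SN2 exchange at the unhindered primary C6, driven by precipitation of NaCl, installs the alkyl iodide before any polyene is present.

**Assembly and ring closure**

Step 26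
Reactants: 41; 42 (E)-1,2-bis(tributylstannyl)ethene
Product: 43 tributyl[(1E,3E,5E,7R,8R,9R,11S,13S)-7,9,11,13-tetrakis[(tert-butyldimethylsilyl)oxy]-16-iodo-8-methylhexadeca-1,3,5-trien-1-yl]stannane
Conditions: 42 (4 equiv), PdCl2(MeCN)2 (5 mol%), DMF, rt, dark
Reagents that add atoms: none
Why: Stille coupling with an excess of the bis-stannane should give the mono-coupled E,E,E-trienylstannane with retention of alkene geometry, and zerovalent palladium without electron-rich phosphines adds to the sp2 C–I bond far faster than to the primary alkyl iodide.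

Step 27
Reactants: 43; 21
Product: 44 C1–C28 seco acid (C5 carboxylic acid; C6 iodide; 3-OTES; 9,11,13,15-tetra-OTBS; all-E pentaene)
Conditions: Pd2(dba)3·CHCl3 (10 mol%), AsPh3, i-Pr2NEt, DMF/THF, rt, dark
Reagents that add atoms: none
Why: A second Stille coupling with the weakly donating arsine ligand should form C21–C22 at room temperature and complete the all-E pentaene, the acid being kept as its ammonium carboxylate.

Step 28
Reactants: 44
Product: 45 S-(pyridin-2-yl) thioester of 44
Conditions: 2,2′-dipyridyl disulfide, PPh3, CH2Cl2, rt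
Reagents that add atoms: 2,2′-dipyridyl disulfide, c1ccc(SSc2ccccn2)nc1
Why: Mukaiyama redox condensation converts the acid into the 2-pyridyl thioester under neutral conditions that leave the pentaene, the alkyl iodide and the silyl ethers alone.

Step 29
Reactants: 45
Product: 46 macrocyclic C5 ketone (28-membered lactone; 3-OTES; 9,11,13,15-tetra-OTBS)
Conditions: NiBr2(4,4′-di-tert-butyl-2,2′-bipyridine) (1.5 equiv), Cp2ZrCl2 (3 equiv), Zn dust (10 equiv), 1,3-dimethyl-2-imidazolidinone/EtOAc, rt, 45 added by syringe pump (final 1 mM), dark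
Reagents that add atoms: none
Why: Proposed new method: Zerovalent nickel (from the nickel dibromide complex and Zn) inserts into the C5–S bond of the chelating 2-pyridyl thioester to give a C5 acylnickel species, Cp2ZrCl2 takes up the thiolate, and zinc-reduced trivalent zirconium (or monovalent nickel) abstracts iodine from C6 to give a primary radical that is captured by the acylnickel centre of the same molecule, after which reductive elimination from trivalent nickel forms the C5–C6 bond. The closest known reaction type is the intermolecular nickel/zirconium-mediated ketone synthesis from 2-pyridyl thioesters and primary alkyl iodides (a reductive acyl–alkyl cross-electrophile coupling) used for neutral fragment unions; here it is run intramolecularly with stoichiometric nickel and slow addition. The closure is a 28-membered macrocyclisation (C(acyl)–C(sp3) bond; ring atoms C1–C27 plus the lactone oxygen), helped by the rigid all-E pentaene. No stereocentre is created, since C5 becomes a ketone whose configuration follows in step 31 from C3, and C2, C3 and the silyl ethers see neither base nor acid. The step needs ring closure to beat dimerisation and C6–H reduction, which high dilution and a full equivalent of nickel (so that each molecule carries its acylnickel before its radical forms) should secure, and it needs chemoselectivity for the thioester over the hindered C1 ester and for the primary iodide, whose neighbours C7 and C8 are plain methylenes with no β-leaving group and which lies far from the pentaene.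

Step 30
Reactants: 46
Product: 47 macrocyclic 3-hydroxy-5-ketone (9,11,13,15-tetra-OTBS)
Conditions: HF·pyridine, pyridine, THF, 0 °C
Reagents that add atoms: none
Why: Buffered fluoride removes the secondary triethylsilyl ether much faster than the four tert-butyldimethylsilyl ethers, freeing only the C3 hydroxyl.

Step 31
Reactants: 47
Product: 48 macrocyclic 3,5-anti-diol (9,11,13,15-tetra-OTBS)
Conditions: Me4NBH(OAc)3, MeCN/AcOH, −30 °C
Reagents that add atoms: none
Why: Evans–Saksena reduction with intramolecular hydride delivery from the C3-bound borohydride through a chair transition state should set C5 (S), 1,3-anti to C3, independently of the macrocycle conformation.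

Step 32
Reactants: 48
Product: 49 CNP0382847.1
Conditions: HF·pyridine, pyridine, THF, rt, dark; reversed-phase purification
Reagents that add atoms: none
Why: Pyridine-buffered HF cleaves the four remaining silyl ethers without the acid or base that would ionise the pentaenyl carbinol at C15 or open the lactone.

**Compound list**

1 | acetaldehyde | CC=O | starting material
2 | (Z)-but-2-ene | C/C=C\C | starting material
3 | (Z)-crotyldiisopinocampheylborane (from (−)-Ipc2BOMe) | C/C=C\CB([C@@H]1C[C@@H]2C[C@H]([C@H]1C)C2(C)C)[C@@H]1C[C@@H]2C[C@H]([C@H]1C)C2(C)C | intermediate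
4 | (2R,3R)-3-methylpent-4-en-2-ol | O[C@H](C)[C@H](C)C=C | intermediate
5 | (E)-but-2-enal | C/C=C/C=O | starting material
6 | (2E,4R,5R)-5-hydroxy-4-methylhex-2-enal | O[C@H](C)[C@H](C)/C=C/C=O | intermediate
7 | iodoform | IC(I)I | starting material
8 | (2R,3R,4E,6E)-7-iodo-3-methylhepta-4,6-dien-2-ol (fragment 1) | O[C@H](C)[C@H](C)/C=C/C=C/I | intermediate
9 | 3-[(4-methoxybenzyl)oxy]propan-1-ol | OCCCOCc1ccc(OC)cc1 | starting material
10 | 3-[(4-methoxybenzyl)oxy]propanal | O=CCCOCc1ccc(OC)cc1 | intermediate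
11 | (S)-4-benzyl-1,3-oxazolidin-2-one | O=C1OC[C@H](Cc2ccccc2)N1 | starting material
12 | butanoyl chloride | CCCC(Cl)=O | starting material
13 | (S)-4-benzyl-3-butanoyl-1,3-oxazolidin-2-one | CCCC(=O)N1[C@@H](Cc2ccccc2)COC1=O | intermediate
14 | dibutylboron (Z)-enolate of 13 | CC/C=C(\OB(CCCC)CCCC)N1[C@@H](Cc2ccccc2)COC1=O | intermediate
15 | (S)-4-benzyl-3-{(2S,3R)-2-ethyl-3-hydroxy-5-[(4-methoxybenzyl)oxy]pentanoyl}-1,3-oxazolidin-2-one | CC[C@H](C(=O)N1[C@@H](Cc2ccccc2)COC1=O)[C@@H](CCOCc3ccc(OC)cc3)O | intermediate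
16 | triethylsilyl ether of 15 (2S,3R) | CC[C@H](C(=O)N1[C@@H](Cc2ccccc2)COC1=O)[C@@H](CCOCc3ccc(OC)cc3)O[Si](CC)(CC)CC | intermediate
17 | (2S,3R)-2-ethyl-5-[(4-methoxybenzyl)oxy]-3-(triethylsilyloxy)pentanoic acid | CC[C@H](C(=O)O)[C@@H](CCOCc1ccc(OC)cc1)O[Si](CC)(CC)CC | intermediate
18 | mixed anhydride of 17 with 2,4,6-trichlorobenzoic acid | CC[C@H](C(=O)OC(=O)c1c(Cl)cc(Cl)cc1Cl)[C@@H](CCOCc2ccc(OC)cc2)O[Si](CC)(CC)CC | intermediate
19 | (2R,3R,4E,6E)-7-iodo-3-methylhepta-4,6-dien-2-yl (2S,3R)-2-ethyl-5-[(4-methoxybenzyl)oxy]-3-(triethylsilyloxy)pentanoate | CC[C@H](C(=O)O[C@H](C)[C@H](C)/C=C/C=C/I)[C@@H](CCOCc1ccc(OC)cc1)O[Si](CC)(CC)CC | intermediate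
20 | (2R,3R,4E,6E)-7-iodo-3-methylhepta-4,6-dien-2-yl (2S,3R)-2-ethyl-5-hydroxy-3-(triethylsilyloxy)pentanoate | CC[C@H](C(=O)O[C@H](C)[C@H](C)/C=C/C=C/I)[C@@H](CCO)O[Si](CC)(CC)CC | intermediate
21 | (3R,4S)-4-({[(2R,3R,4E,6E)-7-iodo-3-methylhepta-4,6-dien-2-yl]oxy}carbonyl)-3-(triethylsilyloxy)hexanoic acid (fragments 1 and 2 joined) | CC[C@H](C(=O)O[C@H](C)[C@H](C)/C=C/C=C/I)[C@@H](CC(=O)O)O[Si](CC)(CC)CC | intermediate
22 | fumaraldehyde bis(dimethyl acetal) | COC(OC)/C=C/C(OC)OC | starting material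
23 | (E)-4,4-dimethoxybut-2-enal | COC(OC)/C=C/C=O | intermediate
24 | (1E,3E)-1-iodo-5,5-dimethoxypenta-1,3-diene | COC(OC)/C=C/C=C/I | intermediate
25 | (2E,4E)-5-iodopenta-2,4-dienal | O=C/C=C/C=C/I | intermediate
26 | (S)-4-benzyl-3-propanoyl-1,3-oxazolidin-2-one | CCC(=O)N1[C@@H](Cc2ccccc2)COC1=O | starting material
27 | dibutylboron (Z)-enolate of 26 | C/C=C(\OB(CCCC)CCCC)N1[C@@H](Cc2ccccc2)COC1=O | intermediate
28 | (S)-4-benzyl-3-[(2S,3R,4E,6E)-3-hydroxy-7-iodo-2-methylhepta-4,6-dienoyl]-1,3-oxazolidin-2-one | I/C=C/C=C/[C@@H](O)[C@H](C)C(=O)N1[C@@H](Cc2ccccc2)COC1=O | intermediate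
29 | (2S,3R,4E,6E)-3-hydroxy-7-iodo-N-methoxy-N,2-dimethylhepta-4,6-dienamide | I/C=C/C=C/[C@@H](O)[C@H](C)C(=O)N(C)OC | intermediate
30 | methyl acetate | CC(=O)OC | starting material
31 | lithium enolate of methyl acetate | [Li]OC(=C)OC | intermediate
32 | methyl (4S,5R,6E,8E)-5-hydroxy-9-iodo-4-methyl-3-oxonona-6,8-dienoate | I/C=C/C=C/[C@@H](O)[C@H](C)C(=O)CC(=O)OC | intermediate
33 | methyl (3R,4R,5R,6E,8E)-3,5-dihydroxy-9-iodo-4-methylnona-6,8-dienoate | I/C=C/C=C/[C@@H](O)[C@H](C)[C@H](O)CC(=O)OC | intermediate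
34 | methyl (3R,4R,5R,6E,8E)-3,5-bis[(tert-butyldimethylsilyl)oxy]-9-iodo-4-methylnona-6,8-dienoate | I/C=C/C=C/[C@@H](O[Si](C)(C)C(C)(C)C)[C@H](C)[C@H](O[Si](C)(C)C(C)(C)C)CC(=O)OC | intermediate
35 | (3R,4R,5R,6E,8E)-3,5-bis[(tert-butyldimethylsilyl)oxy]-9-iodo-4-methylnona-6,8-dienal | I/C=C/C=C/[C@@H](O[Si](C)(C)C(C)(C)C)[C@H](C)[C@H](O[Si](C)(C)C(C)(C)C)CC=O | intermediate
36 | 5-chloropentan-2-one | CC(=O)CCCCl | starting material
37 | [(5-chloropent-1-en-2-yl)oxy]trimethylsilane | C=C(CCCCl)O[Si](C)(C)C | intermediate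
38 | (6R,8R,9R,10R,11E,13E)-8,10-bis[(tert-butyldimethylsilyl)oxy]-1-chloro-6-hydroxy-14-iodo-9-methyltetradeca-11,13-dien-4-one | I/C=C/C=C/[C@@H](O[Si](C)(C)C(C)(C)C)[C@H](C)[C@H](O[Si](C)(C)C(C)(C)C)C[C@@H](O)CC(=O)CCCCl | intermediate
39 | (4S,6S,8R,9R,10R,11E,13E)-8,10-bis[(tert-butyldimethylsilyl)oxy]-1-chloro-14-iodo-9-methyltetradeca-11,13-diene-4,6-diol | I/C=C/C=C/[C@@H](O[Si](C)(C)C(C)(C)C)[C@H](C)[C@H](O[Si](C)(C)C(C)(C)C)C[C@@H](O)C[C@@H](O)CCCCl | intermediate
40 | (1E,3E,5R,6R,7R,9S,11S)-5,7,9,11-tetrakis[(tert-butyldimethylsilyl)oxy]-14-chloro-1-iodo-6-methyltetradeca-1,3-diene | I/C=C/C=C/[C@@H](O[Si](C)(C)C(C)(C)C)[C@H](C)[C@H](O[Si](C)(C)C(C)(C)C)C[C@@H](O[Si](C)(C)C(C)(C)C)C[C@@H](O[Si](C)(C)C(C)(C)C)CCCCl | intermediate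
41 | (1E,3E,5R,6R,7R,9S,11S)-5,7,9,11-tetrakis[(tert-butyldimethylsilyl)oxy]-1,14-diiodo-6-methyltetradeca-1,3-diene (fragment 3) | I/C=C/C=C/[C@@H](O[Si](C)(C)C(C)(C)C)[C@H](C)[C@H](O[Si](C)(C)C(C)(C)C)C[C@@H](O[Si](C)(C)C(C)(C)C)C[C@@H](O[Si](C)(C)C(C)(C)C)CCCI | intermediate
42 | (E)-1,2-bis(tributylstannyl)ethene | CCCC[Sn](CCCC)(CCCC)/C=C/[Sn](CCCC)(CCCC)CCCC | starting material
43 | tributyl[(1E,3E,5E,7R,8R,9R,11S,13S)-7,9,11,13-tetrakis[(tert-butyldimethylsilyl)oxy]-16-iodo-8-methylhexadeca-1,3,5-trien-1-yl]stannane | CCCC[Sn](CCCC)(CCCC)/C=C/C=C/C=C/[C@@H](O[Si](C)(C)C(C)(C)C)[C@H](C)[C@H](O[Si](C)(C)C(C)(C)C)C[C@@H](O[Si](C)(C)C(C)(C)C)C[C@@H](O[Si](C)(C)C(C)(C)C)CCCI | intermediate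
44 | seco acid: C5 carboxylic acid, C6 iodide, C1 ester to O27; 2S,3R,9S,11S,13R,14R,15R,26R,27R; all-E pentaene; 3-OTES; 9,11,13,15-OTBS | CC[C@H](C(=O)O[C@H](C)[C@H](C)/C=C/C=C/C=C/C=C/C=C/[C@@H](O[Si](C)(C)C(C)(C)C)[C@H](C)[C@H](O[Si](C)(C)C(C)(C)C)C[C@@H](O[Si](C)(C)C(C)(C)C)C[C@@H](O[Si](C)(C)C(C)(C)C)CCCI)[C@@H](CC(=O)O)O[Si](CC)(CC)CC | intermediate
45 | S-(pyridin-2-yl) thioester of 44 (same configurations) | CC[C@H](C(=O)O[C@H](C)[C@H](C)/C=C/C=C/C=C/C=C/C=C/[C@@H](O[Si](C)(C)C(C)(C)C)[C@H](C)[C@H](O[Si](C)(C)C(C)(C)C)C[C@@H](O[Si](C)(C)C(C)(C)C)C[C@@H](O[Si](C)(C)C(C)(C)C)CCCI)[C@@H](CC(=O)Sc1ccccn1)O[Si](CC)(CC)CC | intermediate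
46 | macrocyclic C5 ketone; 2S,3R,9S,11S,13R,14R,15R,26R,27R; 3-OTES; 9,11,13,15-OTBS | CC[C@@H]1C(=O)O[C@H](C)[C@H](C)/C=C/C=C/C=C/C=C/C=C/[C@@H](O[Si](C)(C)C(C)(C)C)[C@H](C)[C@H](O[Si](C)(C)C(C)(C)C)C[C@@H](O[Si](C)(C)C(C)(C)C)C[C@@H](O[Si](C)(C)C(C)(C)C)CCCC(=O)C[C@H]1O[Si](CC)(CC)CC | intermediate
47 | macrocyclic 3-hydroxy-5-ketone; 9,11,13,15-OTBS | CC[C@@H]1C(=O)O[C@H](C)[C@H](C)/C=C/C=C/C=C/C=C/C=C/[C@@H](O[Si](C)(C)C(C)(C)C)[C@H](C)[C@H](O[Si](C)(C)C(C)(C)C)C[C@@H](O[Si](C)(C)C(C)(C)C)C[C@@H](O[Si](C)(C)C(C)(C)C)CCCC(=O)C[C@H]1O | intermediate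
48 | macrocyclic (3R,5S)-diol; 9,11,13,15-OTBS | CC[C@@H]1C(=O)O[C@H](C)[C@H](C)/C=C/C=C/C=C/C=C/C=C/[C@@H](O[Si](C)(C)C(C)(C)C)[C@H](C)[C@H](O[Si](C)(C)C(C)(C)C)C[C@@H](O[Si](C)(C)C(C)(C)C)C[C@@H](O[Si](C)(C)C(C)(C)C)CCC[C@H](O)C[C@H]1O | intermediate
49 | CNP0382847.1 (2S,3R,5S,9S,11S,13R,14R,15R,26R,27R; all-E pentaene) | CC[C@@H]1C(=O)O[C@H](C)[C@H](C)/C=C/C=C/C=C/C=C/C=C/[C@@H](O)[C@H](C)[C@H](O)C[C@@H](O)C[C@@H](O)CCC[C@H](O)C[C@H]1O | target

**Totals and risks**

Total step count: 32.
Longest linear sequence: 20 steps (steps 12–20, 22–32, from 22).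

Steps most likely to fail:

1. Step 29. The ring closure may lose to dimerisation, to reduction of the C6 radical to C6–H, or to nickel-induced isomerisation of the pentaene. The fallback forms C5–C6 intermolecularly by the known nickel/zirconium ketone synthesis and closes the ring at the ester. It sets out from 43, 8 and 17 and comes back at 46. Stille coupling of 43 with alcohol 8 (conditions of step 27) gives the pentaene iodo alcohol F1. Acid 17 is esterified with allyl bromide/K2CO3 to the allyl ester F2, DDQ frees the primary alcohol F3, TEMPO/PhI(OAc)2 in aqueous MeCN gives the acid F4, and Mukaiyama redox condensation gives the 2-pyridyl thioester F5. Intermolecular coupling of F5 with F1 under the conditions of step 29 at normal concentration gives the ketone F6. Pd(PPh3)4/PhSiH3 removes the allyl group to give the seco acid F7, and Yamaguchi macrolactonisation onto the C27 hydroxyl gives 46.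

2. Step 22. Facial selectivity at C11 may be poor, because a β-silyloxy group is a weaker 1,3-director than a β-alkoxy group in the open transition state. The fallback uses reagent control in a closed transition state. It sets out from 36 and 35 and comes back at 38. Ketone 36 is enolised at the methyl group with (+)-Ipc2BCl/Et3N to the diisopinocampheylboron enolate F8, which adds to 35 at −78 °C; oxidative work-up gives 38. The reagent enantiomer that reinforces the 1,3-anti preference is to be chosen on a small scale, and F8 is drawn for (+)-Ipc2BCl.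

3. Step 27. The free acid may protodestannylate the trienylstannane, and a slow coupling would let the growing polyene decompose. The fallback masks the acid. It sets out from 21 and 43 and comes back at 44. Acid 21 is converted with allyl bromide/Cs2CO3 to the allyl ester F9, Stille coupling with 43 gives the pentaene allyl ester F10, and Pd(PPh3)4/PhSiH3 (a non-nucleophilic allyl acceptor that spares the C6 iodide) gives 44.

Further compounds
F1 | step 29 | pentaene iodo alcohol (C6 iodide; free 27-OH; 9,11,13,15-OTBS) | O[C@H](C)[C@H](C)/C=C/C=C/C=C/C=C/C=C/[C@@H](O[Si](C)(C)C(C)(C)C)[C@H](C)[C@H](O[Si](C)(C)C(C)(C)C)C[C@@H](O[Si](C)(C)C(C)(C)C)C[C@@H](O[Si](C)(C)C(C)(C)C)CCCI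
F2 | step 29 | allyl (2S,3R)-2-ethyl-5-[(4-methoxybenzyl)oxy]-3-(triethylsilyloxy)pentanoate | CC[C@H](C(=O)OCC=C)[C@@H](CCOCc1ccc(OC)cc1)O[Si](CC)(CC)CC
F3 | step 29 | allyl (2S,3R)-2-ethyl-5-hydroxy-3-(triethylsilyloxy)pentanoate | CC[C@H](C(=O)OCC=C)[C@@H](CCO)O[Si](CC)(CC)CC
F4 | step 29 | (3R,4S)-4-(allyloxycarbonyl)-3-(triethylsilyloxy)hexanoic acid | CC[C@H](C(=O)OCC=C)[C@@H](CC(=O)O)O[Si](CC)(CC)CC
F5 | step 29 | S-(pyridin-2-yl) thioester of F4 | CC[C@H](C(=O)OCC=C)[C@@H](CC(=O)Sc1ccccn1)O[Si](CC)(CC)CC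
F6 | step 29 | open-chain C5 ketone with C1 allyl ester and free 27-OH | O[C@H](C)[C@H](C)/C=C/C=C/C=C/C=C/C=C/[C@@H](O[Si](C)(C)C(C)(C)C)[C@H](C)[C@H](O[Si](C)(C)C(C)(C)C)C[C@@H](O[Si](C)(C)C(C)(C)C)C[C@@H](O[Si](C)(C)C(C)(C)C)CCCC(=O)C[C@@H](O[Si](CC)(CC)CC)[C@H](CC)C(=O)OCC=C
F7 | step 29 | seco acid with C5 ketone and free 27-OH | O[C@H](C)[C@H](C)/C=C/C=C/C=C/C=C/C=C/[C@@H](O[Si](C)(C)C(C)(C)C)[C@H](C)[C@H](O[Si](C)(C)C(C)(C)C)C[C@@H](O[Si](C)(C)C(C)(C)C)C[C@@H](O[Si](C)(C)C(C)(C)C)CCCC(=O)C[C@@H](O[Si](CC)(CC)CC)[C@H](CC)C(=O)O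
F8 | step 22 | diisopinocampheylboron enolate of 36 | C=C(CCCCl)OB([C@H]1C[C@H]2C[C@@H]([C@@H]1C)C2(C)C)[C@H]1C[C@H]2C[C@@H]([C@@H]1C)C2(C)C
F9 | step 27 | allyl ester of 21 | CC[C@H](C(=O)O[C@H](C)[C@H](C)/C=C/C=C/I)[C@@H](CC(=O)OCC=C)O[Si](CC)(CC)CC
F10 | step 27 | allyl ester of 44 | CC[C@H](C(=O)O[C@H](C)[C@H](C)/C=C/C=C/C=C/C=C/C=C/[C@@H](O[Si](C)(C)C(C)(C)C)[C@H](C)[C@H](O[Si](C)(C)C(C)(C)C)C[C@@H](O[Si](C)(C)C(C)(C)C)C[C@@H](O[Si](C)(C)C(C)(C)C)CCCI)[C@@H](CC(=O)OCC=C)O[Si](CC)(CC)CC
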